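The benzophenone is cut inside ring B and not at its crowded carbonyl. Ring B (C1' to C6') carries its only oxygen on C4', para to the ketone, and the ketone sits between O5 and O7 of the chromene; this pattern maps onto a terminal ynone (C1', C6') and a 1-methoxy-3-silyloxybutadiene (C2' to C5'). One Diels–Alder/aromatisation operation forms C1'–C2' and C5'–C6', closes ring B and delivers its free phenol. The precursor is the 6-propynoyl-2,2-dimethyl-8-prenyl-2H-chromene with O5 and O7 capped as methoxymethyl ethers, built from 2,4,6-trihydroxybenzaldehyde by pyran annulation, C8 prenylation, protection, ethynyl addition and oxidation.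

Key step: step 7

Remark on the chemistry: a prenyl ether on O7 would hand C8 a 1,1-dimethylallyl group on [3,3] shift, so the 3-methylbut-2-enyl group is put on C8 by direct C-alkylation of the phenoxide with prenyl bromide.
Remark on the chemistry: the target is achiral; the carbinol of step 5 and the cycloadduct of step 7 are racemic, and their stereocentres are erased in the operation that follows.

Step 1
Reactants: 1 phloroglucinaldehyde (2,4,6-trihydroxybenzaldehyde); 2 tertiary propargylic chloride 3-chloro-3-methylbut-1-yne
Product: 3 aryl propargyl ether 2,6-dihydroxy-4-[(2-methylbut-3-yn-2-yl)oxy]benzaldehyde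
Conditions: 2 (1.1 equiv), DBU (1.2 equiv), CuCl2·2H2O (cat.), MeCN, 0 °C
Reagents that add atoms: none
Why: Copper-catalysed O-alkylation of a phenol with a tertiary propargylic chloride (Williamson-type etherification through a copper acetylide); the 4-hydroxyl, para to the formyl group and outside the hydrogen-bonded chelate, is the most acidic and least hindered, so one equivalent of electrophile should give the mono-ether.

Step 2
Reactants: 3 aryl propargyl ether
Product: 6 chromene aldehyde 5,7-dihydroxy-2,2-dimethyl-2H-chromene-6-carbaldehyde, via allenyl phenol 4 (not isolated), via ortho-quinone methide 5 (not isolated)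
Conditions: xylenes, 140 °C
Reagents that add atoms: none
Why: Aryl propargyl ether Claisen rearrangement to the ortho carbon (C3 and C5 are equivalent), enolisation to 4, 1,5-hydrogen shift to 5 and 6π-oxa-electrocyclisation form the standard thermal cascade to 2,2-dimethyl-2H-chromenes; the ether oxygen stays in the pyran, which fixes the formyl group at C6 between the two hydroxyls.

Step 3
Reactants: 6 chromene aldehyde; 7 prenyl bromide (1-bromo-3-methylbut-2-ene)
Product: 8 prenylated chromene aldehyde 5,7-dihydroxy-2,2-dimethyl-8-(3-methylbut-2-en-1-yl)-2H-chromene-6-carbaldehyde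
Conditions: 7 (1.1 equiv), 10% aq KOH, 0 °C → rt; then 1 M HCl to pH 4
Reagents that add atoms: none
Why: C-alkylation of an ambident phloroglucinol-type phenoxide with an allylic bromide (SN2 at the primary carbon, so the prenyl group arrives unrearranged); water solvates the phenoxide oxygens and steers the electrophile to carbon, and C8, ortho to O7 and para to O5, is the only unsubstituted ring carbon.

Step 4
Reactants: 8 prenylated chromene aldehyde
Product: 9 protected aldehyde 5,7-bis(methoxymethoxy)-2,2-dimethyl-8-(3-methylbut-2-en-1-yl)-2H-chromene-6-carbaldehyde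
Conditions: NaH (2.5 equiv), MOMCl (3 equiv), DMF, 0 °C → rt
Reagents that add atoms: chloromethyl methyl ether (MOMCl), COCCl
Why: Williamson-type etherification of both phenoxides with chloromethyl methyl ether; NaH breaks the hydrogen bond to the aldehyde so that both hydroxyls are capped, which later keeps them from adding to the ynone.

Step 5
Reactants: 9 protected aldehyde
Product: 10 racemic propargylic alcohol 1-[5,7-bis(methoxymethoxy)-2,2-dimethyl-8-(3-methylbut-2-en-1-yl)-2H-chromen-6-yl]prop-2-yn-1-ol
Conditions: HC≡CMgBr (0.5 M in THF, 2 equiv), THF, 0 °C; then sat. aq NH4Cl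
Reagents that add atoms: ethynylmagnesium bromide, C#C[Mg]Br
Why: Grignard 1,2-addition of a small, linear sp-carbon nucleophile that can pass between the two flanking acetal groups; the new carbinol centre forms without control as a racemate and is removed by the oxidation in step 6.

Step 6
Reactants: 10 racemic propargylic alcohol
Product: 11 ynone 1-[5,7-bis(methoxymethoxy)-2,2-dimethyl-8-(3-methylbut-2-en-1-yl)-2H-chromen-6-yl]prop-2-yn-1-one
Conditions: Dess–Martin periodinane (1.3 equiv), CH2Cl2, 0 °C → rt
Reagents that add atoms: none
Why: Dess–Martin oxidation of a secondary benzylic-propargylic alcohol under neutral, non-aqueous conditions that the acetals, both olefins and the terminal alkyne tolerate, with no base present that could trigger conjugate addition to the ynone.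

Step 7
Reactants: 11 ynone; 12 (E)-1-methoxy-3-(trimethylsilyloxy)buta-1,3-diene
Product: 14 protected benzophenone [5,7-bis(methoxymethoxy)-2,2-dimethyl-8-(3-methylbut-2-en-1-yl)-2H-chromen-6-yl](4-hydroxyphenyl)methanone, via cycloadduct 13 (not isolated)
Conditions: 12 (2 equiv), toluene, 80 °C; then 0.1 M aq HCl, THF, 0 °C
Reagents that add atoms: none
Why: The electron-rich diene 12 and the electron-poor alkyne of 11 combine in a thermal, concerted but asynchronous (4+2) cycloaddition in which the CH2 terminus of 12 bonds to the alkyne terminus (C5'–C6') and the methoxy-bearing terminus bonds to the carbon alpha to the ketone (C1'–C2'), giving 1,4-cyclohexadiene 13; dilute acid then hydrolyses the silyl enol ether and expels methanol, so the ring aromatises to the 4-hydroxyphenyl ketone. The closest known reaction type is the Diels–Alder reaction of 1-methoxy-3-silyloxybutadienes with acetylenic ketones and esters, followed by aromatisation to para-hydroxyaryl carbonyl compounds. Ring B is closed by an intermolecular (4+2) cycloaddition that makes both new bonds of the carbocycle in one event. The only stereocentre that appears, the methoxy-bearing carbon of 13, is racemic and is erased on aromatisation, so no stereocontrol is needed. The step needs regioselectivity, secured by the matched polarisation of the partners (largest HOMO coefficient at the diene CH2, largest LUMO coefficient at the alkyne terminus), which places the oxygen para to the carbonyl, and chemoselectivity, secured because the chromene and prenyl olefins are electron-rich and inert to the diene. The acetals on O5 and O7 block 6-endo conjugate closure of a phenol onto the ynone (chromone formation), and the short, cold acid treatment should leave them in place; partial loss would be harmless because step 8 removes them.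

Step 8
Reactants: 14 protected benzophenone
Product: 15 vismiaphenone E, [5,7-dihydroxy-2,2-dimethyl-8-(3-methylbut-2-en-1-yl)-2H-chromen-6-yl](4-hydroxyphenyl)methanone
Conditions: p-TsOH·H2O (0.2 equiv), MeOH, 40 °C
Reagents that add atoms: none
Why: Acid-catalysed transacetalisation of the aryl methoxymethyl ethers to methanol (acetal cleavage), helped at O5 and O7 by relief of crowding and by the hydrogen bond each freed phenol makes to the ketone; catalytic acid at mild temperature should not close the prenyl group onto O7 or add methanol to the chromene.

Compound list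
1 | 2,4,6-trihydroxybenzaldehyde | O=Cc1c(O)cc(O)cc1O | starting material
2 | 3-chloro-3-methylbut-1-yne | C#CC(C)(C)Cl | starting material
3 | 2,6-dihydroxy-4-[(2-methylbut-3-yn-2-yl)oxy]benzaldehyde | O=Cc1c(O)cc(OC(C)(C)C#C)cc1O | intermediate
4 | 2,4,6-trihydroxy-3-(3-methylbuta-1,2-dien-1-yl)benzaldehyde (allenyl phenol, not isolated) | O=Cc1c(O)cc(O)c(C=C=C(C)C)c1O | intermediate
5 | (3Z)-2,6-dihydroxy-3-(3-methylbut-2-en-1-ylidene)-4-oxocyclohexa-1,5-diene-1-carbaldehyde (ortho-quinone methide, not isolated) | O=CC1=C(O)C(=C/C=C(C)C)/C(=O)C=C1O | intermediate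
6 | 5,7-dihydroxy-2,2-dimethyl-2H-chromene-6-carbaldehyde | O=Cc1c(O)cc2OC(C)(C)C=Cc2c1O | intermediate
7 | prenyl bromide (1-bromo-3-methylbut-2-ene) | CC(C)=CCBr | starting material
8 | 5,7-dihydroxy-2,2-dimethyl-8-(3-methylbut-2-en-1-yl)-2H-chromene-6-carbaldehyde | O=Cc1c(O)c(CC=C(C)C)c2OC(C)(C)C=Cc2c1O | intermediate
9 | 5,7-bis(methoxymethoxy)-2,2-dimethyl-8-(3-methylbut-2-en-1-yl)-2H-chromene-6-carbaldehyde | O=Cc1c(OCOC)c(CC=C(C)C)c2OC(C)(C)C=Cc2c1OCOC | intermediate
10 | racemic 1-[5,7-bis(methoxymethoxy)-2,2-dimethyl-8-(3-methylbut-2-en-1-yl)-2H-chromen-6-yl]prop-2-yn-1-ol | C#CC(O)c1c(OCOC)c(CC=C(C)C)c2OC(C)(C)C=Cc2c1OCOC | intermediate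
11 | 1-[5,7-bis(methoxymethoxy)-2,2-dimethyl-8-(3-methylbut-2-en-1-yl)-2H-chromen-6-yl]prop-2-yn-1-one | C#CC(=O)c1c(OCOC)c(CC=C(C)C)c2OC(C)(C)C=Cc2c1OCOC | intermediate
12 | (E)-1-methoxy-3-(trimethylsilyloxy)buta-1,3-diene | CO/C=C/C(=C)O[Si](C)(C)C | starting material
13 | racemic [5,7-bis(methoxymethoxy)-2,2-dimethyl-8-(3-methylbut-2-en-1-yl)-2H-chromen-6-yl][6-methoxy-4-(trimethylsilyloxy)cyclohexa-1,4-dien-1-yl]methanone (cycloadduct, not isolated) | COC1C=C(O[Si](C)(C)C)CC=C1C(=O)c1c(OCOC)c(CC=C(C)C)c2OC(C)(C)C=Cc2c1OCOC | intermediate
14 | [5,7-bis(methoxymethoxy)-2,2-dimethyl-8-(3-methylbut-2-en-1-yl)-2H-chromen-6-yl](4-hydroxyphenyl)methanone (vismiaphenone E 5,7-bis(methoxymethyl) ether) | CC(C)=CCc1c(OCOC)c(C(=O)c2ccc(O)cc2)c(OCOC)c2c1OC(C)(C)C=C2 | intermediate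
15 | vismiaphenone E | CC(C)=CCc1c(O)c(C(=O)c2ccc(O)cc2)c(O)c2c1OC(C)(C)C=C2 | target

Total step count: 8
Longest linear sequence: 8 steps (1 to 15); compounds 2, 7 and 12 are purchased and enter directly.

Steps most likely to fail

Step 7. The terminal ynone may be consumed by polymerisation or by non-pericyclic conjugate addition before the cycloaddition is complete, or the acid aromatisation may be accompanied by acetal loss and decomposition. In that case ring B would be brought in intact, setting out from aldehyde 9 and returning to the route at target 15. 4-(Methoxymethoxy)phenylmagnesium bromide F1, generated from purchased 1-bromo-4-(methoxymethoxy)benzene and Mg turnings in THF, would add to 9 (THF, 0 °C → rt) to give the racemic diaryl carbinol [5,7-bis(methoxymethoxy)-2,2-dimethyl-8-(3-methylbut-2-en-1-yl)-2H-chromen-6-yl][4-(methoxymethoxy)phenyl]methanol F2. Dess–Martin oxidation would give the tris(methoxymethyl) ether of vismiaphenone E F3, and the acid methanolysis of step 8 would remove all three acetals to give 15. The price is the addition of a bulkier aryl nucleophile to the flanked aldehyde, which is known chemistry for benzaldehydes with two ortho alkoxy groups.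

Step 3. O-alkylation of the phenoxide and a second alkylation at C8 with loss of aromaticity may compete with the wanted mono C-alkylation. The prenyl group would then be introduced by cross-coupling, setting out from chromene 6 and returning at protected aldehyde 9 (steps 3 and 4 are both replaced). Iodination at C8, the only free ring position (I2, NaHCO3, THF–H2O, 0 °C), would give 5,7-dihydroxy-8-iodo-2,2-dimethyl-2H-chromene-6-carbaldehyde F4. Protection as in step 4 (NaH, MOMCl, DMF) would give 8-iodo-5,7-bis(methoxymethoxy)-2,2-dimethyl-2H-chromene-6-carbaldehyde F5. Stille coupling with purchased tributyl(3-methylbut-2-en-1-yl)stannane (Pd(PPh3)4, DMF, 90 °C), expected to join the aryl group to the less hindered primary allyl terminus, would then give 9.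

Step 1. Etherification may not stop cleanly at O4: alkylation of an ortho hydroxyl or of a ring carbon of the phloroglucinol nucleus would erode the mono-ether. The pyran ring would then be made by condensation instead of rearrangement, setting out from 1 and returning at chromene 6 (steps 1 and 2 are both replaced). Compound 1 and 3-methylbut-2-enal with ethylenediammonium diacetate (cat.) in toluene at 100 °C should undergo Knoevenagel condensation at C3 and 6π-oxa-electrocyclisation through quinone methide 5 to give 6 directly. Ring closure through an ortho oxygen in place of O4 would be the competing process, and the 8-formyl isomer would have to be separated. This fallback makes no compound outside the list (F0).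

Further compounds
F1 | step 7 | 4-(methoxymethoxy)phenylmagnesium bromide | COCOc1ccc([Mg]Br)cc1
F2 | step 7 | racemic [5,7-bis(methoxymethoxy)-2,2-dimethyl-8-(3-methylbut-2-en-1-yl)-2H-chromen-6-yl][4-(methoxymethoxy)phenyl]methanol | OC(c1ccc(OCOC)cc1)c1c(OCOC)c(CC=C(C)C)c2OC(C)(C)C=Cc2c1OCOC
F3 | step 7 | [5,7-bis(methoxymethoxy)-2,2-dimethyl-8-(3-methylbut-2-en-1-yl)-2H-chromen-6-yl][4-(methoxymethoxy)phenyl]methanone | O=C(c1ccc(OCOC)cc1)c1c(OCOC)c(CC=C(C)C)c2OC(C)(C)C=Cc2c1OCOC
F4 | step 3 | 5,7-dihydroxy-8-iodo-2,2-dimethyl-2H-chromene-6-carbaldehyde | O=Cc1c(O)c(I)c2OC(C)(C)C=Cc2c1O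
F5 | step 3 | 8-iodo-5,7-bis(methoxymethoxy)-2,2-dimethyl-2H-chromene-6-carbaldehyde | O=Cc1c(OCOC)c(I)c2OC(C)(C)C=Cc2c1OCOC
F0 | step 1 | none | none
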